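**Plan**
- Retrosynthesis: the two O-acetyl groups and the bond from C7 to the 4-hydroxy-3,5-dimethoxyphenyl ring are cut first (aryl Grignard onto a C7 aldehyde, benzylic oxygen removed afterwards). C5–C6 and C3–C4 are then cut as two aldol bonds, leaving 3-(4-hydroxy-3-methoxyphenyl)propanal and two molecules of acetaldehyde.
- Enabling feature: the acyclic segment C3(O)–C4H2–C5(O)–C6H2–C7, with oxygen on C3 and C5 in a 1,3-syn relation and plain methylenes at C4 and C6, is a 3,5-dihydroxy aldehyde with C7 at the aldehyde level. No ring is involved; the two benzene rings are bought.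
- Forward: the chain grows from the guaiacyl end. The C1–C3 aldehyde takes up C4/C5 and C6/C7 from acetaldehyde in one enzymatic pot and rests as a lactol. The syringyl ring is added at C7, all hydroxyls are acetylated, the benzylic C–O bond and the benzyl ether are hydrogenolysed, and the one aryl acetate is removed.
- Stereochemistry: both stereocentres (3R,5S in the target, a syn pair) come from the aldolase. The carbinol made at C7 by the Grignard addition is uncontrolled and is erased.

Key step: step 2

Remark: target numbering runs from the CH2 on the 4-hydroxy-3-methoxyphenyl ring (C1) to the CH2 on the 4-hydroxy-3,5-dimethoxyphenyl ring (C7); in the aldehyde, lactol and carbinol intermediates the same two centres are both labelled R only because numbering and substituent priorities differ, and no centre is inverted anywhere.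
Remark: an aldolase variant that binds a 3-arylpropanal is assumed to be obtainable by screening or engineering from the known acetaldehyde-tolerant variants that accept non-phosphorylated aldehydes.

**Step 1**
Reactants: 1 methyl 3-(4-hydroxy-3-methoxyphenyl)propanoate
Product: 2 3-(4-hydroxy-3-methoxyphenyl)propanal
Conditions: i-Bu2AlH (2.2 equiv), CH2Cl2, −78 °C; then aq. potassium sodium tartrate
Reagents that add atoms: none
Why: Partial ester reduction with diisobutylaluminium hydride: one equivalent is taken up by the phenol, and the aluminium hemiacetal formed by the second is stable at −78 °C, so the aldehyde is released only on work-up and is not reduced further.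

**Step 2**
Reactants: 2 3-(4-hydroxy-3-methoxyphenyl)propanal; 3 acetaldehyde (two molecules incorporated)
Product: 6 (4R,6R)-6-[2-(4-hydroxy-3-methoxyphenyl)ethyl]oxane-2,4-diol as its anomer mixture, via (3R)-3-hydroxy-5-(4-hydroxy-3-methoxyphenyl)pentanal 4 (not isolated), via (3R,5R)-3,5-dihydroxy-7-(4-hydroxy-3-methoxyphenyl)heptanal 5 (not isolated)
Conditions: 2-deoxy-D-ribose-5-phosphate aldolase (E. coli enzyme, acetaldehyde-tolerant variant with opened acceptor site, cell-free lysate), 3 (2.5 equiv, fed slowly), triethanolamine buffer pH 7.5, 10% DMSO, 25 °C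
Reagents that add atoms: none
Why: Proposed new method: the active-site lysine condenses with acetaldehyde to an enamine that adds to the aldehyde of 2, hydrolysis of the iminium frees mono-aldol 4, and 4 is taken up again as acceptor for a second enamine addition to give 5, so that C3–C4 and C5–C6 (target numbering) form in one pot. The closest known reaction type is the sequential addition of two acetaldehyde molecules to chloroacetaldehyde, acetaldehyde or 3-azidopropanal by this aldolase, which gives the syn-3,5-dihydroxy lactols used for statin side chains; the tandem reaction has not been run on a 3-arylpropanal, whose aryl group should point out of the acceptor site toward solvent as the azidoethyl group of the known acceptor does. No ring of the target is closed; the only ring is that of the resting lactol 6, formed reversibly by 6-exo-trig addition of the δ-hydroxyl of 5 to its aldehyde carbon. Both new stereocentres are controlled by the enzyme, which delivers the enamine to the same carbonyl face in each round (R at the carbinol of 4, then 3R,5R in 5, the syn pattern of the statin lactol), and the second round should take only correctly configured 4, which corrects leakage in the first. The step needs cross-addition to win over acetaldehyde self-addition and must stop after two rounds: slow feeding keeps 2 in excess over free acetaldehyde, and lactol formation masks the aldehyde of 5 against a third addition.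

**Step 3**
Reactants: 7 4-bromo-2,6-dimethoxyphenol
Product: 8 2-(benzyloxy)-5-bromo-1,3-dimethoxybenzene
Conditions: BnBr (1.1 equiv), K2CO3 (1.5 equiv), DMF, rt
Reagents that add atoms: benzyl bromide, BrCc1ccccc1
Why: Williamson ether synthesis: the phenoxide formed with K2CO3 is alkylated by the reactive benzylic bromide, and the benzyl ether masks the acidic hydrogen that would otherwise quench the Grignard reagent of step 4.

**Step 4**
Reactants: 6 (4R,6R)-6-[2-(4-hydroxy-3-methoxyphenyl)ethyl]oxane-2,4-diol; 8 2-(benzyloxy)-5-bromo-1,3-dimethoxybenzene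
Product: 10 (3R,5R)-1-[4-(benzyloxy)-3,5-dimethoxyphenyl]-7-(4-hydroxy-3-methoxyphenyl)heptane-1,3,5-triol as a mixture of C1 epimers, via [4-(benzyloxy)-3,5-dimethoxyphenyl]magnesium bromide 9 (not isolated)
Conditions: 8 (5.5 equiv), Mg turnings, cat. I2, THF, reflux; then 6 in THF, 0 °C to rt; aq. NH4Cl
Reagents that add atoms: none
Why: Grignard addition to a lactol through its ring-opened hydroxy-aldehyde magnesium salt: three equivalents of 9 are spent on the phenol and the two hydroxyls and a further one adds to the aldehyde; the benzylic carbinol centre forms without control, which does not matter because step 6 removes its oxygen, and the two aldolase-set centres are not touched.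

**Step 5**
Reactants: 10 (3R,5R)-1-[4-(benzyloxy)-3,5-dimethoxyphenyl]-7-(4-hydroxy-3-methoxyphenyl)heptane-1,3,5-triol
Product: 11 (3R,5R)-7-[4-(acetyloxy)-3-methoxyphenyl]-1-[4-(benzyloxy)-3,5-dimethoxyphenyl]heptane-1,3,5-triyl triacetate (C1 epimers)
Conditions: Ac2O (8 equiv), pyridine, cat. DMAP, CH2Cl2, 0 °C to rt
Reagents that add atoms: acetic anhydride, CC(=O)OC(C)=O
Why: DMAP-catalysed acyl transfer (exhaustive acetylation): all four hydroxyls are esterified, which places the two acetates of the target, turns the benzylic hydroxyl into a group that hydrogenolyses readily, and leaves no free hydroxyl that could cyclise onto the benzylic carbon.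

**Step 6**
Reactants: 11 (3R,5R)-7-[4-(acetyloxy)-3-methoxyphenyl]-1-[4-(benzyloxy)-3,5-dimethoxyphenyl]heptane-1,3,5-triyl triacetate
Product: 12 (3R,5S)-1-[4-(acetyloxy)-3-methoxyphenyl]-7-(4-hydroxy-3,5-dimethoxyphenyl)heptane-3,5-diyl diacetate
Conditions: H2 (1 atm), Pd/C (10 wt% Pd), EtOAc–AcOH (10:1), rt
Reagents that add atoms: none
Why: Heterogeneous catalytic hydrogenolysis: the aryl benzyl ether is cleaved to the phenol and the benzylic C–OAc bond on the now para-hydroxylated, electron-rich ring is reduced to CH2, while the secondary alkyl acetates and the aryl acetate, which have no benzylic C–O bond, remain; the two stereocentres are not involved.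

**Step 7**
Reactants: 12 (3R,5S)-1-[4-(acetyloxy)-3-methoxyphenyl]-7-(4-hydroxy-3,5-dimethoxyphenyl)heptane-3,5-diyl diacetate
Product: 13 (3R,5S)-1-(4-hydroxy-3-methoxyphenyl)-7-(4-hydroxy-3,5-dimethoxyphenyl)heptane-3,5-diyl diacetate (CNP0327377.1)
Conditions: pyrrolidine (3 equiv), MeCN, 0 °C to rt
Reagents that add atoms: none
Why: Chemoselective aminolysis of an aryl ester: phenoxide is a far better leaving group than a secondary alkoxide, so pyrrolidine should remove only the phenolic acetate and leave the two alkyl acetates, which are too far from any free hydroxyl for acyl migration.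

**Compound list**
1 | methyl 3-(4-hydroxy-3-methoxyphenyl)propanoate | COC(=O)CCc1ccc(O)c(OC)c1 | starting material
2 | 3-(4-hydroxy-3-methoxyphenyl)propanal | COc1cc(CCC=O)ccc1O | intermediate
3 | acetaldehyde | CC=O | starting material
4 | (3R)-3-hydroxy-5-(4-hydroxy-3-methoxyphenyl)pentanal | COc1cc(CC[C@H](CC=O)O)ccc1O | intermediate
5 | (3R,5R)-3,5-dihydroxy-7-(4-hydroxy-3-methoxyphenyl)heptanal | COc1cc(CC[C@H](C[C@H](CC=O)O)O)ccc1O | intermediate
6 | (4R,6R)-6-[2-(4-hydroxy-3-methoxyphenyl)ethyl]oxane-2,4-diol (anomer mixture) | COc1cc(CC[C@@H]2C[C@@H](O)CC(O)O2)ccc1O | intermediate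
7 | 4-bromo-2,6-dimethoxyphenol | COc1cc(Br)cc(OC)c1O | starting material
8 | 2-(benzyloxy)-5-bromo-1,3-dimethoxybenzene | COc1cc(Br)cc(OC)c1OCc1ccccc1 | intermediate
9 | [4-(benzyloxy)-3,5-dimethoxyphenyl]magnesium bromide | COc1cc([Mg]Br)cc(OC)c1OCc1ccccc1 | intermediate
10 | (3R,5R)-1-[4-(benzyloxy)-3,5-dimethoxyphenyl]-7-(4-hydroxy-3-methoxyphenyl)heptane-1,3,5-triol (C1 epimers) | COc1cc(CC[C@H](C[C@H](CC(O)c2cc(OC)c(OCc3ccccc3)c(OC)c2)O)O)ccc1O | intermediate
11 | (3R,5R)-7-[4-(acetyloxy)-3-methoxyphenyl]-1-[4-(benzyloxy)-3,5-dimethoxyphenyl]heptane-1,3,5-triyl triacetate (C1 epimers) | COc1cc(CC[C@H](C[C@H](CC(OC(C)=O)c2cc(OC)c(OCc3ccccc3)c(OC)c2)OC(C)=O)OC(C)=O)ccc1OC(C)=O | intermediate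
12 | (3R,5S)-1-[4-(acetyloxy)-3-methoxyphenyl]-7-(4-hydroxy-3,5-dimethoxyphenyl)heptane-3,5-diyl diacetate | COc1cc(CC[C@H](C[C@H](CCc2cc(OC)c(O)c(OC)c2)OC(C)=O)OC(C)=O)ccc1OC(C)=O | intermediate
13 | (3R,5S)-1-(4-hydroxy-3-methoxyphenyl)-7-(4-hydroxy-3,5-dimethoxyphenyl)heptane-3,5-diyl diacetate | COc1cc(CC[C@H](C[C@H](CCc2cc(OC)c(O)c(OC)c2)OC(C)=O)OC(C)=O)ccc1O | target

**Step count and risks**
Total steps: 7. Longest linear sequence: 6 (steps 1, 2, 4, 5, 6, 7); step 3 is a one-step side branch that joins at step 4.

Steps most likely to fail: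

1. Step 2. The acceptor site may not take up the arylpropanal, so that acetaldehyde self-addition outruns cross-addition, or turnover may stop after the first addition. The fallback uses known chemistry, sets out from 2 and comes back at 6. The phenol of 2 is silylated (TBSCl, imidazole, DMF) to 3-[4-(tert-butyldimethylsilyloxy)-3-methoxyphenyl]propanal F1. An enantioselective vinylogous Mukaiyama aldol addition of 1-methoxy-1,3-bis(trimethylsilyloxy)buta-1,3-diene, catalysed by Ti(OiPr)4 and BINOL (antipode chosen to give the R carbinol; acidic desilylating work-up), should give methyl (5R)-7-[4-(tert-butyldimethylsilyloxy)-3-methoxyphenyl]-5-hydroxy-3-oxoheptanoate F2. Narasaka–Prasad reduction (Et2BOMe, NaBH4, THF–MeOH, −78 °C) sets the syn relation through the boron chelate and gives methyl (3R,5R)-7-[4-(tert-butyldimethylsilyloxy)-3-methoxyphenyl]-3,5-dihydroxyheptanoate F3. PPTS in warm toluene closes (4R,6R)-6-{2-[4-(tert-butyldimethylsilyloxy)-3-methoxyphenyl]ethyl}-4-hydroxyoxan-2-one F4. i-Bu2AlH at −78 °C reduces it to (4R,6R)-6-{2-[4-(tert-butyldimethylsilyloxy)-3-methoxyphenyl]ethyl}oxane-2,4-diol F5, and Bu4NF buffered with AcOH frees the phenol to give 6.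

2. Step 4. Deprotonation at three sites may give a poorly soluble magnesium phenoxide-alkoxide aggregate, so that ring opening and addition stall while base-induced retro-aldol cleavage or elimination of the aldolate consumes material. The fallback sets out from 6 and comes back at 13. The phenol of 6 is benzylated (BnBr, K2CO3, MeCN, rt) to (4R,6R)-6-{2-[4-(benzyloxy)-3-methoxyphenyl]ethyl}oxane-2,4-diol F6, which dissolves in THF and carries only two acidic hydrogens. About 3.5 equivalents of 9 should then give (3R,5R)-1-[4-(benzyloxy)-3,5-dimethoxyphenyl]-7-[4-(benzyloxy)-3-methoxyphenyl]heptane-1,3,5-triol F7. Acetylation (Ac2O, pyridine, DMAP) gives (3R,5R)-1-[4-(benzyloxy)-3,5-dimethoxyphenyl]-7-[4-(benzyloxy)-3-methoxyphenyl]heptane-1,3,5-triyl triacetate F8. One hydrogenolysis over Pd/C removes both benzyl ethers and the benzylic acetate and gives 13 directly, so no aryl acetate is ever made and the selective deacetylation is not needed.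

3. Step 6. The benzyl ether may be lost quickly while the benzylic C–O bond resists hydrogenolysis, or the para-hydroxybenzylic acetate may solvolyse instead of being reduced. The fallback sets out from 11 and comes back at 12. Ionic hydrogenation (Et3SiH, CF3CO2H, CH2Cl2, 0 °C) reduces the benzylic acetate through the benzylic cation with hydride transfer from silicon, and should give (3R,5S)-1-[4-(acetyloxy)-3-methoxyphenyl]-7-[4-(benzyloxy)-3,5-dimethoxyphenyl]heptane-3,5-diyl diacetate F9. No free hydroxyl is present to trap the cation. A separate mild hydrogenolysis (H2, Pd/C, EtOAc) then removes only the benzyl ether and gives 12; any benzyl ether already lost in the acid step gives 12 as well.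

**Further compounds**
F1 | step 2 | 3-[4-(tert-butyldimethylsilyloxy)-3-methoxyphenyl]propanal | COc1cc(CCC=O)ccc1O[Si](C)(C)C(C)(C)C
F2 | step 2 | methyl (5R)-7-[4-(tert-butyldimethylsilyloxy)-3-methoxyphenyl]-5-hydroxy-3-oxoheptanoate | COc1cc(CC[C@H](CC(=O)CC(=O)OC)O)ccc1O[Si](C)(C)C(C)(C)C
F3 | step 2 | methyl (3R,5R)-7-[4-(tert-butyldimethylsilyloxy)-3-methoxyphenyl]-3,5-dihydroxyheptanoate | COc1cc(CC[C@H](C[C@H](CC(=O)OC)O)O)ccc1O[Si](C)(C)C(C)(C)C
F4 | step 2 | (4R,6R)-6-{2-[4-(tert-butyldimethylsilyloxy)-3-methoxyphenyl]ethyl}-4-hydroxyoxan-2-one | COc1cc(CC[C@@H]2C[C@@H](O)CC(=O)O2)ccc1O[Si](C)(C)C(C)(C)C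
F5 | step 2 | (4R,6R)-6-{2-[4-(tert-butyldimethylsilyloxy)-3-methoxyphenyl]ethyl}oxane-2,4-diol | COc1cc(CC[C@@H]2C[C@@H](O)CC(O)O2)ccc1O[Si](C)(C)C(C)(C)C
F6 | step 4 | (4R,6R)-6-{2-[4-(benzyloxy)-3-methoxyphenyl]ethyl}oxane-2,4-diol | COc1cc(CC[C@@H]2C[C@@H](O)CC(O)O2)ccc1OCc1ccccc1
F7 | step 4 | (3R,5R)-1-[4-(benzyloxy)-3,5-dimethoxyphenyl]-7-[4-(benzyloxy)-3-methoxyphenyl]heptane-1,3,5-triol | COc1cc(CC[C@H](C[C@H](CC(O)c2cc(OC)c(OCc3ccccc3)c(OC)c2)O)O)ccc1OCc1ccccc1
F8 | step 4 | (3R,5R)-1-[4-(benzyloxy)-3,5-dimethoxyphenyl]-7-[4-(benzyloxy)-3-methoxyphenyl]heptane-1,3,5-triyl triacetate | COc1cc(CC[C@H](C[C@H](CC(OC(C)=O)c2cc(OC)c(OCc3ccccc3)c(OC)c2)OC(C)=O)OC(C)=O)ccc1OCc1ccccc1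
F9 | step 6 | (3R,5S)-1-[4-(acetyloxy)-3-methoxyphenyl]-7-[4-(benzyloxy)-3,5-dimethoxyphenyl]heptane-3,5-diyl diacetate | COc1cc(CC[C@H](C[C@H](CCc2cc(OC)c(OCc3ccccc3)c(OC)c2)OC(C)=O)OC(C)=O)ccc1OC(C)=O
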